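**Strategy.** Everything rests on disconnecting the C2–C3 bond of the pyranone ring C. In the key step the diazo carbon of an aryl diazomethyl ketone (future C3) becomes a chiral dirhodium carbenoid. It inserts into the benzylic C–H bond of the neighbouring 4-(benzyloxy)benzyl aryl ether (future C2), closing the heterocycle and setting C2 in one operation. The step exploits the C2–H bond of the target, which lies between ring oxygen O1 and the 4-oxygenated ring B and is 1,6-related to C3 through the C4 carbonyl and ring A. The precursor is an open-chain, fully protected phloroacetophenone-derived diazoketone. The 3-hydroxyl follows by trans-selective Rubottom oxidation.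

Key step: step 6

Abbreviations: Bn = benzyl; PBB = 4-(benzyloxy)benzyl, CH2–C6H4–OCH2Ph.
Assumption: the sense of induction of the chiral dirhodium catalyst on this substrate must be assigned by experiment. The route is written with whichever enantiomer of Rh2(PTTL)4 favours the (2S)-flavanone.

Step 1
Reactants: 1 2′,4′,6′-trihydroxyacetophenone; 2 4-(benzyloxy)benzyl alcohol
Product: 3 1-{3-[4-(benzyloxy)benzyl]-2,4,6-trihydroxyphenyl}ethanone
Conditions: 1 (3 equiv), p-TsOH·H2O (cat.), 1,4-dioxane, 60 °C, slow addition of 2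
Reagents that add atoms: none
Why: Acid-catalysed Friedel–Crafts benzylation through the oxygen-stabilised 4-(benzyloxy)benzyl cation of 2 should alkylate the phloroglucinol nucleus at C3, which is equivalent to C5, so only one mono-C-benzyl product is possible, the excess of 1 suppresses a second alkylation, and the phenol of the new benzyl unit arrives already protected.

Step 2
Reactants: 3 1-{3-[4-(benzyloxy)benzyl]-2,4,6-trihydroxyphenyl}ethanone
Product: 4 1-{4-(benzyloxy)-3-[4-(benzyloxy)benzyl]-2,6-dihydroxyphenyl}ethanone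
Conditions: BnBr (1.0 equiv), K2CO3 (1.1 equiv), acetone, 20 °C
Reagents that add atoms: benzyl bromide, BrCc1ccccc1
Why: Williamson etherification with one equivalent of halide should take the 4-hydroxyl, the most acidic phenol (para to the acetyl group and not hydrogen-bonded to it), as is usual in partial alkylations of phloroacetophenones, while the two ortho hydroxyls stay free.

Step 3
Reactants: 4 1-{4-(benzyloxy)-3-[4-(benzyloxy)benzyl]-2,6-dihydroxyphenyl}ethanone; 5 4-(benzyloxy)benzyl chloride
Product: 6 1-{4-(benzyloxy)-3-[4-(benzyloxy)benzyl]-6-[4-(benzyloxy)benzyloxy]-2-hydroxyphenyl}ethanone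
Conditions: 5 (1.1 equiv), K2CO3, KI (cat.), DMF, 40 °C
Reagents that add atoms: none
Why: Williamson etherification should take the less hindered ortho hydroxyl (6-OH, next to H-5) and leave the 2-OH that is flanked by the C-benzyl group and chelated to the ketone, as is usual for 3-alkylphloroacetophenones; the ether placed at C6 is para to the C-benzyl carbon, which later fixes the benzyl group at C6 and not C8 of the chromanone.

Step 4
Reactants: 6 1-{4-(benzyloxy)-3-[4-(benzyloxy)benzyl]-6-[4-(benzyloxy)benzyloxy]-2-hydroxyphenyl}ethanone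
Product: 7 (E)-1-{4-(benzyloxy)-3-[4-(benzyloxy)benzyl]-6-[4-(benzyloxy)benzyloxy]-2-hydroxyphenyl}-3-(dimethylamino)prop-2-en-1-one
Conditions: Me2NCH(OMe)2 (3 equiv), toluene, 100 °C
Reagents that add atoms: N,N-dimethylformamide dimethyl acetal, COC(OC)N(C)C
Why: Condensation of the methyl ketone with the amide acetal (enaminone formation) runs under neutral conditions that spare the acid-sensitive PBB ether and tolerate the chelated phenol, and gives the (E)-vinylogous amide.

Step 5
Reactants: 7 (E)-enaminone
Product: 9 benzyl 3-(benzyloxy)-2-[4-(benzyloxy)benzyl]-5-[4-(benzyloxy)benzyloxy]-6-(diazoacetyl)phenyl carbonate, via hydroxy diazoketone 8 (not isolated)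
Conditions: 4-acetamidobenzenesulfonyl azide (1.2 equiv), MeCN, 20 °C, dark; then Et3N, DMAP (cat.), CbzCl, 0 °C
Reagents that add atoms: 4-acetamidobenzenesulfonyl azide, CC(=O)Nc1ccc(cc1)S(=O)(=O)N=[N+]=[N-]; benzyl chloroformate, O=C(Cl)OCc1ccccc1
Why: Diazo transfer to an enaminone, in which the sulfonyl azide adds across the electron-rich C=C bond and the triazoline fragments to the diazoketone and a sulfonylformamidine, needs no enolate and so avoids acyl migration and chromone closure; the chelated phenol is then acylated by the chloroformate under DMAP catalysis, which a diazoketone tolerates.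

Step 6
Reactants: 9 benzyl 3-(benzyloxy)-2-[4-(benzyloxy)benzyl]-5-[4-(benzyloxy)benzyloxy]-6-(diazoacetyl)phenyl carbonate
Product: 10 (2S)-7-(benzyloxy)-6-[4-(benzyloxy)benzyl]-5-(benzyloxycarbonyloxy)-2-[4-(benzyloxy)phenyl]chroman-4-one
Conditions: Rh2(PTTL)4 (dirhodium tetrakis[N-phthaloyl-tert-leucinate], 1 mol%; the antipode that furnishes (2S)-10), CH2Cl2, 0 °C, slow addition of 9
Reagents that add atoms: none
Why: Loss of N2 from 9 at the dirhodium catalyst gives an electrophilic rhodium carbenoid at the future C3, which inserts into one of the two enantiotopic hydrogens of the O1–CH2–aryl group through a concerted, asynchronous three-centre transition state with hydride-transfer character, forming the C2–C3 and C3–H bonds at once. The closest known reaction type is the chiral dirhodium carboxylate-catalysed intramolecular C–H insertion of 2-alkoxyaryl diazoketones to chroman-4-ones, which is established for ether C–H bonds including benzylic ones. Ring C closes as a six-membered ring by 1,6-insertion (carbenoid carbon and C–H carbon joined through C4, C4a, C8a and O1), while the other activated C–H bonds (the 7-O-benzyl methylene, the diarylmethane CH2 and the carbonate CH2) cannot reach the carbenoid through a five- or six-membered transition state. The new stereocentre C2 is controlled by the chiral carboxylate ligands, which differentiate the two enantiotopic C–H bonds; the (2S) descriptor of 10 is the spatial arrangement that becomes (2R) once C3 carries oxygen. The step needs chemoselectivity for C–H insertion over attack of O1 on the carbenoid (five-membered oxonium ylide, then 1,2-benzyl shift to a 2-benzylbenzofuran-3-one) and over reaction at the other ortho oxygen: O1 is a poorly basic aryl ether oxygen whose lone pair is drawn into the acylated ring A, the C2–H bond is doubly activated by O1 and the 4-benzyloxyphenyl ring, and the 5-oxygen is masked as a carbonate with little nucleophilicity and no C–H bond in reach. Any shortfall in enantiomeric purity should be corrected by recrystallisation of 10 or 13.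

Step 7
Reactants: 10 (2S)-flavanone
Product: 13 (2R,3R)-7-(benzyloxy)-6-[4-(benzyloxy)benzyl]-5-(benzyloxycarbonyloxy)-2-[4-(benzyloxy)phenyl]-3-hydroxychroman-4-one, via silyl enol ether 11 (not isolated), via trimethylsilyloxy ketone 12 (not isolated)
Conditions: TMSOTf, Et3N, CH2Cl2, 0 °C, dark; then DMDO, acetone–CH2Cl2, −40 °C; then aq. citric acid, THF, 20 °C
Reagents that add atoms: dimethyldioxirane, CC1(C)OO1; trimethylsilyl triflate, C[Si](C)(C)OS(=O)(=O)C(F)(F)F (silicon only in 11 and 12)
Why: Rubottom oxidation: soft enolization avoids a free enolate that could expel the O1 phenoxide and erode C2, and dimethyldioxirane should epoxidise the C3–C4 enol ether on the face opposite the C2 aryl group, so that after silyl shift and hydrolysis the C3 hydroxyl stands trans to the aryl group (3R), as known for flavanone silyl enol ethers.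

Step 8
Reactants: 13 protected (2R,3R)-dihydroflavonol
Product: 14 gericudranin E, (2R,3R)-3,5,7-trihydroxy-6-(4-hydroxybenzyl)-2-(4-hydroxyphenyl)chroman-4-one
Conditions: H2 (1 atm), 10% Pd/C, EtOAc–MeOH, 20 °C
Reagents that add atoms: none
Why: Catalytic hydrogenolysis should cleave the three benzyl ethers and the benzyl carbonate (the latter losing CO2) under mild conditions in which the C4 ketone, the C2–O1 bond and both stereocentres of dihydroflavonols normally persist.

**Compound list**

1 | 2′,4′,6′-trihydroxyacetophenone | CC(=O)c1c(O)cc(O)cc1O | starting material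
2 | 4-(benzyloxy)benzyl alcohol | OCc1ccc(OCc2ccccc2)cc1 | starting material
3 | 1-{3-[4-(benzyloxy)benzyl]-2,4,6-trihydroxyphenyl}ethanone | CC(=O)c1c(O)cc(O)c(Cc2ccc(OCc3ccccc3)cc2)c1O | intermediate
4 | 1-{4-(benzyloxy)-3-[4-(benzyloxy)benzyl]-2,6-dihydroxyphenyl}ethanone | CC(=O)c1c(O)cc(OCc2ccccc2)c(Cc2ccc(OCc3ccccc3)cc2)c1O | intermediate
5 | 4-(benzyloxy)benzyl chloride | ClCc1ccc(OCc2ccccc2)cc1 | starting material
6 | 1-{4-(benzyloxy)-3-[4-(benzyloxy)benzyl]-6-[4-(benzyloxy)benzyloxy]-2-hydroxyphenyl}ethanone | CC(=O)c1c(OCc2ccc(OCc3ccccc3)cc2)cc(OCc2ccccc2)c(Cc2ccc(OCc3ccccc3)cc2)c1O | intermediate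
7 | (E)-1-{4-(benzyloxy)-3-[4-(benzyloxy)benzyl]-6-[4-(benzyloxy)benzyloxy]-2-hydroxyphenyl}-3-(dimethylamino)prop-2-en-1-one | CN(C)/C=C/C(=O)c1c(OCc2ccc(OCc3ccccc3)cc2)cc(OCc2ccccc2)c(Cc2ccc(OCc3ccccc3)cc2)c1O | intermediate
8 | 1-{4-(benzyloxy)-3-[4-(benzyloxy)benzyl]-6-[4-(benzyloxy)benzyloxy]-2-hydroxyphenyl}-2-diazoethanone | [N-]=[N+]=CC(=O)c1c(OCc2ccc(OCc3ccccc3)cc2)cc(OCc2ccccc2)c(Cc2ccc(OCc3ccccc3)cc2)c1O | intermediate (not isolated)
9 | benzyl 3-(benzyloxy)-2-[4-(benzyloxy)benzyl]-5-[4-(benzyloxy)benzyloxy]-6-(diazoacetyl)phenyl carbonate | [N-]=[N+]=CC(=O)c1c(OCc2ccc(OCc3ccccc3)cc2)cc(OCc2ccccc2)c(Cc2ccc(OCc3ccccc3)cc2)c1OC(=O)OCc1ccccc1 | intermediate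
10 | (2S)-7-(benzyloxy)-6-[4-(benzyloxy)benzyl]-5-(benzyloxycarbonyloxy)-2-[4-(benzyloxy)phenyl]chroman-4-one | O=C1c2c(cc(OCc3ccccc3)c(Cc3ccc(OCc4ccccc4)cc3)c2OC(=O)OCc2ccccc2)O[C@H](c2ccc(OCc3ccccc3)cc2)C1 | intermediate
11 | benzyl (2S)-7-(benzyloxy)-6-[4-(benzyloxy)benzyl]-2-[4-(benzyloxy)phenyl]-4-(trimethylsilyloxy)-2H-chromen-5-yl carbonate | C[Si](C)(C)OC1=C[C@@H](c2ccc(OCc3ccccc3)cc2)Oc2cc(OCc3ccccc3)c(Cc3ccc(OCc4ccccc4)cc3)c(OC(=O)OCc3ccccc3)c12 | intermediate (not isolated)
12 | (2R,3R)-7-(benzyloxy)-6-[4-(benzyloxy)benzyl]-5-(benzyloxycarbonyloxy)-2-[4-(benzyloxy)phenyl]-3-(trimethylsilyloxy)chroman-4-one | O=C1c2c(cc(OCc3ccccc3)c(Cc3ccc(OCc4ccccc4)cc3)c2OC(=O)OCc2ccccc2)O[C@H](c2ccc(OCc3ccccc3)cc2)[C@H]1O[Si](C)(C)C | intermediate (not isolated)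
13 | (2R,3R)-7-(benzyloxy)-6-[4-(benzyloxy)benzyl]-5-(benzyloxycarbonyloxy)-2-[4-(benzyloxy)phenyl]-3-hydroxychroman-4-one | O=C1c2c(cc(OCc3ccccc3)c(Cc3ccc(OCc4ccccc4)cc3)c2OC(=O)OCc2ccccc2)O[C@H](c2ccc(OCc3ccccc3)cc2)[C@H]1O | intermediate
14 | gericudranin E, (2R,3R)-3,5,7-trihydroxy-6-(4-hydroxybenzyl)-2-(4-hydroxyphenyl)chroman-4-one | O=C1c2c(cc(O)c(Cc3ccc(O)cc3)c2O)O[C@H](c2ccc(O)cc2)[C@H]1O | target

**Total step count:** 8. **Longest linear sequence:** 8 steps (1 to 14).

**Steps most likely to fail**

Step 6. The carbenoid may be captured by O1 to give an oxonium ylide that rearranges by 1,2-benzyl shift, or the insertion may proceed with insufficient enantioselectivity. The fallback sets out from 9 and still closes the ring through the C2–C3 bond. Oxidation of the diazoketone with DMDO in acetone should give the arylglyoxal, benzyl 3-(benzyloxy)-2-[4-(benzyloxy)benzyl]-5-[4-(benzyloxy)benzyloxy]-6-(oxoacetyl)phenyl carbonate F1. Irradiation of F1 with visible light (about 420–450 nm, degassed benzene) excites the 1,2-dicarbonyl chromophore. Its aldehyde oxygen abstracts a hydrogen from the O–CH2–aryl group and the 1,6-biradical collapses (Norrish–Yang-type photocyclisation of 2-alkoxyaryl 1,2-dicarbonyl compounds to 3-hydroxychroman-4-ones). This should give the racemic trans ketol F2 directly, with the C3 hydroxyl already in place. Separation of the enantiomers by preparative chromatography on a chiral stationary phase brings the route back at 13, so steps 6 and 7 are bypassed.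

Step 5. The hydroxy enaminone may close to a chromone or form a triazole instead of transferring the diazo group, or the free-phenol diazoketone may decompose before acylation. The fallback sets out from 6. Riley oxidation (SeO2, pyridine, 1,4-dioxane–H2O, 90 °C) should give the 2-hydroxyarylglyoxal, 2-{4-(benzyloxy)-3-[4-(benzyloxy)benzyl]-6-[4-(benzyloxy)benzyloxy]-2-hydroxyphenyl}-2-oxoacetaldehyde F3. Condensation with p-toluenesulfonylhydrazide gives the aldehyde monotosylhydrazone F4, and Et3N then expels sulfinate (Bamford–Stevens-type diazo formation). The route is rejoined at 8, which is acylated with benzyl chloroformate as in the second half of step 5.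

Step 3. Alkylation may occur at the 2-hydroxyl instead of the 6-hydroxyl, or go on to the diether, giving regioisomeric ethers that are hard to separate. The fallback sets out from 1 and fixes the position of the PBB ether by symmetry before the carbon substituent is introduced.
- Monobenzylation of 1 at the 4-hydroxyl (BnBr, one equivalent, K2CO3, acetone) gives 1-[4-(benzyloxy)-2,6-dihydroxyphenyl]ethanone F5, whose two ortho hydroxyls are equivalent.
- Alkylation with one equivalent of 5 (K2CO3, DMF) can then give only one monoether, 1-{4-(benzyloxy)-2-[4-(benzyloxy)benzyloxy]-6-hydroxyphenyl}ethanone F6, the remaining hydroxyl being chelated.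
- C-Benzylation of the lithium phenoxide of F6 with 5 (LiOtBu, toluene, 80 °C) returns to 6. Ortho C-alkylation of a phenoxide in a non-polar medium should occur at the only free position ortho to the phenoxide oxygen, between the hydroxyl and the 4-benzyloxy group. Acid is avoided because the PBB aryl ether is acid-labile.

**Further compounds**

F1 | step 6 | benzyl 3-(benzyloxy)-2-[4-(benzyloxy)benzyl]-5-[4-(benzyloxy)benzyloxy]-6-(oxoacetyl)phenyl carbonate (arylglyoxal) | O=CC(=O)c1c(OCc2ccc(OCc3ccccc3)cc2)cc(OCc2ccccc2)c(Cc2ccc(OCc3ccccc3)cc2)c1OC(=O)OCc1ccccc1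
F2 | step 6 | racemic trans ketol, 1:1 mixture of 13 and its (2S,3S) enantiomer | O=C1c2c(cc(OCc3ccccc3)c(Cc3ccc(OCc4ccccc4)cc3)c2OC(=O)OCc2ccccc2)O[C@H](c2ccc(OCc3ccccc3)cc2)[C@H]1O.O=C1c2c(cc(OCc3ccccc3)c(Cc3ccc(OCc4ccccc4)cc3)c2OC(=O)OCc2ccccc2)O[C@@H](c2ccc(OCc3ccccc3)cc2)[C@@H]1O
F3 | step 5 | 2-{4-(benzyloxy)-3-[4-(benzyloxy)benzyl]-6-[4-(benzyloxy)benzyloxy]-2-hydroxyphenyl}-2-oxoacetaldehyde | O=CC(=O)c1c(OCc2ccc(OCc3ccccc3)cc2)cc(OCc2ccccc2)c(Cc2ccc(OCc3ccccc3)cc2)c1O
F4 | step 5 | (E)-monotosylhydrazone of F3 at the aldehyde carbon | Cc1ccc(cc1)S(=O)(=O)N/N=C/C(=O)c1c(OCc2ccc(OCc3ccccc3)cc2)cc(OCc2ccccc2)c(Cc2ccc(OCc3ccccc3)cc2)c1O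
F5 | step 3 | 1-[4-(benzyloxy)-2,6-dihydroxyphenyl]ethanone | CC(=O)c1c(O)cc(OCc2ccccc2)cc1O
F6 | step 3 | 1-{4-(benzyloxy)-2-[4-(benzyloxy)benzyloxy]-6-hydroxyphenyl}ethanone | CC(=O)c1c(O)cc(OCc2ccccc2)cc1OCc1ccc(OCc2ccccc2)cc1
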